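**Assumptions (one line each)**
- Prostanoid numbering is used for atom labels (C1 = ester carbon, ring = C8–C12); the target is (7S,8R,12S).
- Cyclopentadiene is freshly cracked from commercial dicyclopentadiene.
- In step 1 the major lactone is taken to be the endo-hydroxy isomer (OH cis to the ring CH2), which is the C7/C8 relationship the target needs.
- In step 2 the wanted (3R,3aS,6aS)-alcohol is taken to be the slow-reacting enantiomer; if the lipase prefers it, its acetate is collected and cleaved enzymatically instead.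
- THP ethers are epimeric mixtures at the acetal carbon; this centre is removed in step 12.

**Retrosynthetic overview**
1. Endgame: 7-OAc and 10-I go on last; the C9 ketone comes from oxidising a C9 allylic alcohol, so the enone is reached by a 1,3-carbonyl transposition and not by enolate (aldol) chemistry.
2. C5=C6: Z-selective Wittig opening of a bicyclic lactol (C6 is the former lactone carbonyl) installs C1–C5.
3. C12–C13: α-selective, Z-retentive (Z)-oct-2-enylbarium 1,2-addition to the convex face of a cis-fused enone-lactone sets C12 with OH cis to the C8 chain.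
4. Key step: the C7–C8 bond, the C7/C8 relative configuration and the lactone all come from one aqueous hetero-Diels–Alder/lactonisation of cyclopentadiene with glyoxylic acid (lipase-resolved); allylic oxidation then gives the enone-lactone.
5. Rings: the carbocycle is the intact cyclopentadiene ring; the γ-lactone forms first (step 1), acts as the stereocontrol element, and is opened in step 8.

**Route**

Step 1
Reactants: 1 cyclopenta-1,3-diene; 2 glyoxylic acid (50% aq.)
Product: 3 (±)-(3R*,3aS*,6aS*)-3-hydroxy-3,3a,4,6a-tetrahydro-2H-cyclopenta[b]furan-2-one (4-endo-hydroxy-2-oxabicyclo[3.3.0]oct-7-en-3-one; cis-fused, OH on the concave face)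
Conditions: H2O (pH ≈ 1), 40 °C, 24 h; major endo-OH isomer (≈3:1) separated by crystallisation/chromatography
Reagents that add atoms: none beyond the listed reactants
Why: Aqueous hetero-Diels–Alder of the activated aldehyde (endo-CO2H) followed by acid-promoted allylic C–O ionisation and recapture by the carboxylate (lactonisation) forms C7–C8; the endo adduct gives the endo-OH lactone (the anti C7/C8 relationship of the target) and the cis ring fusion fixes C8/C9.

Step 2
Reactants: 3 (±)-hydroxy-lactone
Product: 4 (3R,3aS,6aS)-3-hydroxy-3,3a,4,6a-tetrahydro-2H-cyclopenta[b]furan-2-one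
Conditions: Pseudomonas fluorescens lipase, vinyl acetate, rt, to ~50% conversion; chromatography
Reagents that add atoms: none (vinyl acetate acylates only the unwanted enantiomer)
Why: Lipase-catalysed kinetic resolution (enantioselective transesterification) of the secondary α-hydroxy-lactone sets the absolute configuration at C7, C8 and C9.

Step 3
Reactants: 4 hydroxy-lactone
Product: 5 (3R,3aR,6aS)-3-(tetrahydro-2H-pyran-2-yloxy)-3,3a,4,6a-tetrahydro-2H-cyclopenta[b]furan-2-one
Conditions: 3,4-dihydro-2H-pyran, PPTS (cat.), CH2Cl2, rt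
Reagents that add atoms: 3,4-dihydro-2H-pyran, C1=COCCC1
Why: Acid-catalysed acetalisation; THP is chosen over a silyl ether because it cannot migrate to the C9/C12 alkoxides formed in steps 6–8 and comes off under mild acid next to a β-hydroxy ketone.

Step 4
Reactants: 5 THP-lactone
Product: 6 (3R,3aR,6aS)-3-(tetrahydro-2H-pyran-2-yloxy)-3,3a-dihydro-2H-cyclopenta[b]furan-2,4(6aH)-dione (enone-lactone; C12 ketone, C10=C11)
Conditions: CrO3, 3,5-dimethylpyrazole, CH2Cl2, −20 °C
Reagents that add atoms: chromium trioxide, O=[Cr](=O)=O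
Why: Allylic C–H oxidation at the only allylic methylene (C12); the other allylic C–H (C9) is deactivated by the acyloxy group, so the γ-acyloxy enone results.

Step 5
Reactants: 7 (Z)-oct-2-en-1-ol
Product: 8 (Z)-1-chlorooct-2-ene
Conditions: NCS, Me2S, CH2Cl2, −20 → 0 °C
Reagents that add atoms: N-chlorosuccinimide, O=C1CCC(=O)N1Cl
Why: Corey–Kim allylic chlorination (SN2 on the alkoxysulfonium) proceeds without allylic transposition or Z→E isomerisation.

Step 6
Reactants: 6 enone-lactone; 8 (Z)-1-chlorooct-2-ene
Product: 9 (3R,3aR,4R,6aS)-4-hydroxy-4-[(2Z)-oct-2-en-1-yl]-3-(tetrahydro-2H-pyran-2-yloxy)-3,3a,4,6a-tetrahydro-2H-cyclopenta[b]furan-2-one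
Conditions: active Ba (BaI2 + 2 Li biphenylide, THF); 8, −78 °C, 30 min; then 6 (1.0 equiv), −78 °C; NH4Cl quench at −78 °C
Reagents that add atoms: none beyond the listed reactants
Why: Allylbarium reagents add to ketones 1,2 at the α-carbon with retention of Z geometry; attack on the convex face of the cis-fused bicycle (anti to the C8–C7 bond and the endo-OTHP) sets C12 with OH cis to the C8 chain. Any translactonised isomer (lactone on O12) converges in steps 7–8.

Step 7
Reactants: 9 hydroxy-lactone
Product: 10 lactol: 4-[(2Z)-oct-2-en-1-yl]-3-(tetrahydro-2H-pyran-2-yloxy)-3,3a,4,6a-tetrahydro-2H-cyclopenta[b]furan-2,4-diol (configuration as 9; anomeric mixture)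
Conditions: DIBAL-H (2.5 equiv), CH2Cl2, −78 °C; Rochelle salt
Reagents that add atoms: none
Why: Partial hydride reduction of a γ-lactone stops at the lactol at −78 °C; the free tertiary OH only consumes one extra equivalent.

Step 8
Reactants: 10 lactol; 11 (4-carboxybutyl)triphenylphosphonium bromide
Product: 12 (5Z,7S,8R,9S,12R,14Z)-9,12-dihydroxy-7-(tetrahydro-2H-pyran-2-yloxy)prosta-5,10,14-trienoic acid
Conditions: 11 (5 equiv), KHMDS (10 equiv), THF, 0 °C; then 10, 0 °C → rt; pH 5 work-up
Reagents that add atoms: none beyond the listed reactants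
Why: Wittig olefination of the lactol (open hydroxy-aldehyde form) with a salt-free non-stabilised ylide gives the 5Z alkene and frees C9–OH; C7, C8, C9 and C12 are untouched.

Step 9
Reactants: 12 acid
Product: 13 methyl (5Z,7S,8R,9S,12R,14Z)-9,12-dihydroxy-7-(tetrahydro-2H-pyran-2-yloxy)prosta-5,10,14-trienoate
Conditions: TMSCHN2, PhMe/MeOH (4:1), 0 °C
Reagents that add atoms: trimethylsilyldiazomethane, C[Si](C)(C)C=[N+]=[N-]
Why: Neutral diazoalkane esterification methylates only the carboxylic acid.

Step 10
Reactants: 13 diol ester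
Product: 14 methyl (5Z,7S,8R,12R,14Z)-12-hydroxy-9-oxo-7-(tetrahydro-2H-pyran-2-yloxy)prosta-5,10,14-trienoate
Conditions: activated MnO2 (20 equiv), CH2Cl2, rt
Reagents that add atoms: none
Why: Chemoselective oxidation of the secondary allylic C9–OH (the tertiary C12–OH cannot oxidise) completes the 1,3-carbonyl transposition; C8 already has the thermodynamically preferred configuration (trans to the octenyl chain), so it is not at risk once it becomes α to the ketone.

Step 11
Reactants: 14 enone
Product: 15 methyl (5Z,7S,8R,12S,14Z)-12-hydroxy-10-iodo-9-oxo-7-(tetrahydro-2H-pyran-2-yloxy)prosta-5,10,14-trienoate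
Conditions: I2 (2.5 equiv), pyridine/CH2Cl2 (1:1), 0 °C → rt, dark
Reagents that add atoms: iodine, II
Why: Johnson α-iodination of an enone (pyridine conjugate addition, enolate iodination, elimination); doing it while C7 carries an ether avoids E1cB loss of a β-acyloxy group. The C12 descriptor changes from R to S only because iodine changes CIP priorities.

Step 12
Reactants: 15 iodo-enone THP ether
Product: 16 methyl (5Z,7S,8R,12S,14Z)-7,12-dihydroxy-10-iodo-9-oxoprosta-5,10,14-trienoate
Conditions: PPTS (0.2 equiv), MeOH, 35 °C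
Reagents that add atoms: none
Why: Mild acid-catalysed acetal exchange removes THP; these are the conditions that β-hydroxy-cyclopentanones of the PGE type tolerate without dehydration or retro-aldol.

Step 13
Reactants: 16 diol
Product: 17 7-acetoxy-7,8-dihydroiodovulone I (target)
Conditions: Ac2O (1.5 equiv), pyridine, CH2Cl2, 0 °C, short reaction time, no DMAP
Reagents that add atoms: acetic anhydride, CC(=O)OC(C)=O
Why: Acylation is selective for the secondary C7–OH over the tertiary C12–OH; low temperature and weak base limit E1cB elimination to the dienone.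

**Compound list**
1 | cyclopenta-1,3-diene | C1=CCC=C1 | starting material
2 | glyoxylic acid | O=CC(=O)O | starting material
3 | (±)-4-endo-hydroxy-2-oxabicyclo[3.3.0]oct-7-en-3-one (relative configuration shown, racemic) | O[C@H]1C(=O)O[C@H]2C=CC[C@@H]12 | intermediate
4 | (3R,3aS,6aS)-3-hydroxy-3,3a,4,6a-tetrahydro-2H-cyclopenta[b]furan-2-one | O[C@H]1C(=O)O[C@H]2C=CC[C@@H]12 | intermediate
5 | (3R,3aR,6aS)-3-(THP-oxy)-3,3a,4,6a-tetrahydro-2H-cyclopenta[b]furan-2-one | O1CCCCC1O[C@H]1C(=O)O[C@H]2C=CC[C@@H]12 | intermediate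
6 | (3R,3aR,6aS)-3-(THP-oxy)-3,3a-dihydro-2H-cyclopenta[b]furan-2,4(6aH)-dione | O1CCCCC1O[C@H]1C(=O)O[C@H]2C=CC(=O)[C@@H]12 | intermediate
7 | (Z)-oct-2-en-1-ol | CCCCC/C=C\CO | starting material
8 | (Z)-1-chlorooct-2-ene | CCCCC/C=C\CCl | intermediate
9 | (3R,3aR,4R,6aS)-4-hydroxy-4-[(2Z)-oct-2-enyl]-3-(THP-oxy)-3,3a,4,6a-tetrahydro-2H-cyclopenta[b]furan-2-one | CCCCC/C=C\C[C@@]1(O)C=C[C@@H]2OC(=O)[C@H](OC3CCCCO3)[C@H]12 | intermediate
10 | corresponding lactol (anomeric mixture) | CCCCC/C=C\C[C@@]1(O)C=C[C@@H]2OC(O)[C@H](OC3CCCCO3)[C@H]12 | intermediate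
11 | (4-carboxybutyl)triphenylphosphonium bromide | OC(=O)CCCC[P+](c1ccccc1)(c1ccccc1)c1ccccc1.[Br-] | starting material
12 | (5Z,7S,8R,9S,12R,14Z)-9,12-dihydroxy-7-(THP-oxy)prosta-5,10,14-trienoic acid | CCCCC/C=C\C[C@@]1(O)C=C[C@H](O)[C@@H]1[C@H](/C=C\CCCC(=O)O)OC1CCCCO1 | intermediate
13 | methyl ester of 12 | CCCCC/C=C\C[C@@]1(O)C=C[C@H](O)[C@@H]1[C@H](/C=C\CCCC(=O)OC)OC1CCCCO1 | intermediate
14 | methyl (5Z,7S,8R,12R,14Z)-12-hydroxy-9-oxo-7-(THP-oxy)prosta-5,10,14-trienoate | CCCCC/C=C\C[C@@]1(O)C=CC(=O)[C@@H]1[C@H](/C=C\CCCC(=O)OC)OC1CCCCO1 | intermediate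
15 | methyl (5Z,7S,8R,12S,14Z)-12-hydroxy-10-iodo-9-oxo-7-(THP-oxy)prosta-5,10,14-trienoate | CCCCC/C=C\C[C@@]1(O)C=C(I)C(=O)[C@@H]1[C@H](/C=C\CCCC(=O)OC)OC1CCCCO1 | intermediate
16 | methyl (5Z,7S,8R,12S,14Z)-7,12-dihydroxy-10-iodo-9-oxoprosta-5,10,14-trienoate | CCCCC/C=C\C[C@@]1(O)C=C(I)C(=O)[C@@H]1[C@H](/C=C\CCCC(=O)OC)O | intermediate
17 | 7-acetoxy-7,8-dihydroiodovulone I | CCCCC/C=C\C[C@@]1(O)C=C(I)C(=O)[C@@H]1[C@H](/C=C\CCCC(=O)OC)OC(C)=O | target

**Totals**
- Total steps: 13.
- Longest linear sequence: 12 (steps 1–4, then 6–13, from cyclopentadiene); step 5 is a one-step side branch.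

**Three steps most likely to fail, with fallbacks**
- **Step 6 (allylbarium addition).** Risks are enolisation and β-elimination of the γ-acyloxy enone, and α/γ or 1,2/1,4 erosion. Fallback: bring the chain in as an alkyne. SE2′ addition of tributyl(octa-1,2-dien-3-yl)stannane with BF3·OEt2 gives the oct-2-ynyl carbinol, and Lindlar semihydrogenation then gives the Z-olefin (one extra step).
- **Step 4 (allylic oxidation).** Risks are the transposed α-acyloxy enone and over-oxidation. Fallback: switch to the ene/[2,3] manifold. SeO2 (cat.)/t-BuOOH hydroxylates C12 without moving the alkene, and Dess–Martin oxidation then gives 6 (one extra step).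
- **Step 8 (Wittig on the α-alkoxy lactol).** Risks are C7 epimerisation under the basic ylide and sluggish ring-opening. Fallback: Stork–Zhao olefination of 10 (Ph3P=CHI) to the (Z)-vinyl iodide, then Pd-catalysed Negishi coupling with the zinc reagent from methyl 4-iodobutanoate. This gives 13 directly and removes step 9.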